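**Retrosynthetic overview**
1. Target 18 ⇐ cyclopropyl ketone 17: the last step sets C8 together with the labile C1 (asymmetric hydrogenation with dynamic kinetic resolution).
2. 17 ⇐ dienyl butenolide 16 (cyclopropanation of C4=C5) ⇐ diketo butenolide 14 (C4 ketone converted to the C4=C5 alkene).
3. 14 ⇐ locally symmetric 2-alkyl-5-methylcyclohexane-1,3-dione 9 + alkynoate 11: a desymmetrising two-carbon ring expansion inserts C2/C3 into one of the two diastereotopic C1–C(=O) bonds, builds the eight-membered ring and the butenolide, and fixes C6.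
4. 9 ⇐ dione 2 (from orcinol by arene hydrogenation) + allylic carbonate 5 (Ir allylic alkylation sets C9; hydroboration/Suzuki coupling completes the side chain).
5. Ring order: six-membered carbocycle (from the arene) → eight-membered ring and butenolide in one operation → cyclopropane.

Assumption 1 (numbering used in names): ring carbons C1–C8. C1 carries the side chain, C2=C3 is the butenolide alkene (C2 bears the lactone OCH2, C3 the lactone C=O), C4/C5 are the cyclopropane carbons, C6 is CHMe, C7 is CH2, C8 is the carbinol carbon, C9 is the side-chain methine. The target is 1R,4R,5R,6S,8S,9S in this numbering.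
Assumption 2: where a chiral ligand or catalyst antipode is named, it is the one expected by analogy; the mirror-image one is used if the observed sense is opposite. C1 in 14–17 is an epimerisable centre, so it is left undefined there and fixed in step 11.

**Route**

Step 1
Reactants: 1 orcinol (5-methylbenzene-1,3-diol)
Product: 2 5-methylcyclohexane-1,3-dione
Conditions: H2 (70 bar), Rh/Al2O3 (5 wt % Rh), NaOH (1.1 equiv), H2O, 50 °C; then HCl to pH 3
Reagents that add atoms: none
Why: Partial arene hydrogenation of the resorcinolate (dihydroresorcinol process) takes up one H2 and stops at the vinylogous carboxylate, so the aromatic ring becomes a mirror-symmetric dione with no stereocentre.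

Step 2
Reactants: 3 (E)-but-2-ene-1,4-diol
Product: 4 (E)-4-hydroxybut-2-en-1-yl acetate
Conditions: Ac2O (1.0 equiv), Et3N, DMAP (cat.), CH2Cl2, −20 °C
Reagents that add atoms: acetic anhydride CC(=O)OC(C)=O
Why: Statistical mono-acylation of a symmetric diol (diol and diacetate are separated and recycled); no stereocentre.

Step 3
Reactants: 4 (E)-4-hydroxybut-2-en-1-yl acetate
Product: 5 (E)-4-[(methoxycarbonyl)oxy]but-2-en-1-yl acetate
Conditions: ClCO2Me, pyridine, CH2Cl2, 0 °C
Reagents that add atoms: methyl chloroformate COC(=O)Cl
Why: O-acylation gives the allylic methyl carbonate, which ionises much faster than the acetate at the other terminus in the next step.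

Step 4
Reactants: 2 5-methylcyclohexane-1,3-dione (2 equiv); 5 (E)-4-[(methoxycarbonyl)oxy]but-2-en-1-yl acetate
Product: 6 (2S)-2-(4-methyl-2,6-dioxocyclohexyl)but-3-en-1-yl acetate
Conditions: [Ir(cod)Cl]2 (2 mol %), (Ra,R,R)-binaphthyl bis(1-phenylethyl)phosphoramidite (4 mol %), TBD (8 mol %), THF, 23 °C
Reagents that add atoms: none
Why: Iridium-catalysed asymmetric allylic alkylation: the soft dione enolate (formed by the methoxide released from the carbonate) attacks the substituted allyl terminus (branched selectivity), and the phosphoramidite controls the face so that C9 is S.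

Step 5
Reactants: 6 (2S)-2-(4-methyl-2,6-dioxocyclohexyl)but-3-en-1-yl acetate; 7 1-bromo-2-methylprop-1-ene
Product: 9 (2S)-6-methyl-2-(4-methyl-2,6-dioxocyclohexyl)hept-5-en-1-yl acetate, via alkylborane 8 (not isolated)
Conditions: 9-BBN (2.2 equiv), THF, 0 → 23 °C; then 7, PdCl2(dppf) (5 mol %), AsPh3, Cs2CO3, DMF/H2O, 23 °C; acidic work-up
Reagents that add atoms: none
Why: Anti-Markovnikov hydroboration of the terminal vinyl group followed by B-alkyl Suzuki–Miyaura coupling installs the trisubstituted alkene (one equivalent of borane is held by the enol and released on work-up); C9 is untouched.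

Step 6
Reactants: 10 tert-butyldimethyl(prop-2-yn-1-yloxy)silane
Product: 11 methyl 4-[(tert-butyldimethylsilyl)oxy]but-2-ynoate
Conditions: n-BuLi, THF, −78 °C; ClCO2Me, −78 → 0 °C
Reagents that add atoms: methyl chloroformate COC(=O)Cl
Why: Acylation of the lithium acetylide gives the alkynoate; no stereocentre.

Step 7 (key step)
Reactants: 9 (2S)-6-methyl-2-(4-methyl-2,6-dioxocyclohexyl)hept-5-en-1-yl acetate; 11 methyl 4-[(tert-butyldimethylsilyl)oxy]but-2-ynoate
Product: 14 diketo butenolide (6S,9S; eight-membered ring), via potassium cyclobutenoxide 12 (not isolated), via ring-expanded silyl ether 13 (not isolated)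
Conditions: KH (1.05 equiv), THF, 0 °C; toluene, homochiral 3,4,5-trifluorophenyl binaphthyl spiro ammonium bromide (10 mol %, the enantiomer that delivers the drawn C6 configuration), 11 (1.1 equiv), −40 → 0 °C; then HF·pyridine, THF, 0 → 23 °C
Reagents that add atoms: none
Why: Proposed new method: the potassium enolate of 9, carried into toluene as an ion pair with the chiral ammonium cation, adds through C1 to the β-carbon of 11 (the carbon bearing CH2OSi), the allenolate then attacks one of the two diastereotopic ring carbonyls (4-exo aldol on the pro-S CH2C(=O) arm of the CHMe carbon, selected by the chiral cation) to give 12, and retro-aldol cleavage of the old C1–C(=O) bond releases the stabilised C1 enolate, so C2/C3 are inserted and C6 becomes S; HF then removes the silyl group and the (Z)-γ-hydroxy ester closes to the butenolide; the closest known reaction type is the base-mediated two-carbon ring expansion of cyclic β-keto esters and 2-alkyl-1,3-diones with acetylenic esters or arynes (Michael addition, aldol, retro-aldol), combined here with chiral phase-transfer ion pairing as used for enolate additions to alkynoates.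

Step 8
Reactants: 14 diketo butenolide
Product: 15 C4 allylic alcohol (C4 epimers, used as the mixture)
Conditions: NaBH4, CeCl3·7H2O, MeOH, −78 °C
Reagents that add atoms: none
Why: Luche reduction is 1,2-selective and prefers the conjugated C4 ketone (acyl group on the butenolide) over the saturated C8 ketone; the new C4 carbinol centre is removed in the next step.

Step 9
Reactants: 15 C4 allylic alcohol
Product: 16 dienyl butenolide (C2=C3–C4=C5; C8 ketone)
Conditions: Burgess reagent, toluene, 50 °C
Reagents that add atoms: none
Why: Burgess dehydration (syn Ei elimination of the sulfamate) can only take a hydrogen from C5 because C3 has none, giving the ring-cis C4=C5 alkene.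

Step 10
Reactants: 16 dienyl butenolide
Product: 17 cyclopropyl ketone (4R,5R,6S,9S)
Conditions: CH2N2 (excess, Et2O), Pd(OAc)2 (5 mol %), Et2O, 0 °C
Reagents that add atoms: diazomethane C=[N+]=[N-]
Why: Palladium-catalysed cyclopropanation with diazomethane reacts only at the cis-disubstituted C4=C5 bond (the tetrasubstituted butenolide alkene and the trisubstituted side-chain alkene are too hindered), and the methylene adds anti to the allylic C6 methyl group (minimised allylic strain, peripheral attack), which sets 4R,5R.

Step 11
Reactants: 17 cyclopropyl ketone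
Product: 18 target CNP0267808.2
Conditions: H2 (8 bar), trans-RuH(BH4)[(R)-xylbinap][(S,S)-dpen] (1 mol %), DBU (10 mol %), iPrOH, 25 °C
Reagents that add atoms: none
Why: Noyori asymmetric ketone hydrogenation under dynamic kinetic resolution: C1 (α to the C8 ketone, γ to the butenolide carbonyl) epimerises through the enol, and the catalyst reduces the epimer whose side chain lies anti to the incoming hydride, adding hydride to the Re face of C8 to give the 1,8-cis (1R,8S) alcohol while alkenes, lactone and acetate are untouched.

**Compound list**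
1 | orcinol (5-methylbenzene-1,3-diol) | Cc1cc(O)cc(O)c1 | starting material
2 | 5-methylcyclohexane-1,3-dione | CC1CC(=O)CC(=O)C1 | intermediate
3 | (E)-but-2-ene-1,4-diol | OC/C=C/CO | starting material
4 | (E)-4-hydroxybut-2-en-1-yl acetate | CC(=O)OC/C=C/CO | intermediate
5 | (E)-4-[(methoxycarbonyl)oxy]but-2-en-1-yl acetate | CC(=O)OC/C=C/COC(=O)OC | intermediate
6 | (2S)-2-(4-methyl-2,6-dioxocyclohexyl)but-3-en-1-yl acetate | CC(=O)OC[C@@H](C=C)C1C(=O)CC(C)CC1=O | intermediate
7 | 1-bromo-2-methylprop-1-ene | CC(C)=CBr | starting material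
8 | alkylborane: B-alkyl-9-BBN adduct of 6 at the terminal carbon | CC(=O)OC[C@@H](CCB1C2CCCC1CCC2)C1C(=O)CC(C)CC1=O | intermediate (not isolated)
9 | (2S)-6-methyl-2-(4-methyl-2,6-dioxocyclohexyl)hept-5-en-1-yl acetate | CC(=O)OC[C@@H](CCC=C(C)C)C1C(=O)CC(C)CC1=O | intermediate
10 | tert-butyldimethyl(prop-2-yn-1-yloxy)silane | C#CCO[Si](C)(C)C(C)(C)C | starting material
11 | methyl 4-[(tert-butyldimethylsilyl)oxy]but-2-ynoate | COC(=O)C#CCO[Si](C)(C)C(C)(C)C | intermediate
12 | potassium cyclobutenoxide: bicyclo[4.2.0]oct-7-ene with C1–C4 bond, C8 ketone, CH2OSi on C2, CO2Me on C3 | CC(=O)OC[C@@H](CCC=C(C)C)C12C(CO[Si](C)(C)C(C)(C)C)=C(C(=O)OC)C1([O-])C[C@@H](C)CC2=O.[K+] | intermediate (not isolated)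
13 | ring-expanded silyl ether: cyclooct-2-ene-4,8-dione with C1 side chain, C2 CH2OSi, C3 CO2Me, (6S)-methyl | CC(=O)OC[C@@H](CCC=C(C)C)C1/C(CO[Si](C)(C)C(C)(C)C)=C(C(=O)OC)\C(=O)C[C@@H](C)CC1=O | intermediate (not isolated)
14 | diketo butenolide: eight-membered ring fused at C2=C3 to the butenolide, C=O at C4 and C8, (6S)-methyl, (9S) side chain (2S)-1-acetoxy-6-methylhept-5-en-2-yl on C1 (C1 labile) | CC(=O)OC[C@@H](CCC=C(C)C)C1C2=C(C(=O)OC2)C(=O)C[C@@H](C)CC1=O | intermediate
15 | C4 allylic alcohol: as 14 with CH(OH) at C4 (C4 epimers; C6 geometry as in 14, formal descriptor R) | CC(=O)OC[C@@H](CCC=C(C)C)C1C2=C(C(=O)OC2)C(O)C[C@@H](C)CC1=O | intermediate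
16 | dienyl butenolide: as 14 with ring-cis C4=C5 in place of the C4 ketone (6S,9S) | CC(=O)OC[C@@H](CCC=C(C)C)C1C2=C(C(=O)OC2)/C=C\[C@@H](C)CC1=O | intermediate
17 | cyclopropyl ketone: cis-cyclopropane at C4/C5 (4R,5R), 6S, 9S, C8 ketone (C1 labile) | CC(=O)OC[C@@H](CCC=C(C)C)C1C2=C(C(=O)OC2)[C@@H]2C[C@@H]2[C@@H](C)CC1=O | intermediate
18 | CNP0267808.2: crenulide-type tricycle, 1R,4R,5R,6S,8S,9S; C8 hydroxyl, C6 methyl, C1 side chain (2S)-1-acetoxy-6-methylhept-5-en-2-yl | CC(=O)OC[C@@H](CCC=C(C)C)[C@@H]1C2=C(C(=O)OC2)[C@@H]2C[C@@H]2[C@@H](C)C[C@@H]1O | target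

**Step count and risks**
Total step count: 11. Longest linear sequence: 9 (steps 2, 3, 4, 5, 7, 8, 9, 10, 11, from 3; 8 from orcinol).

Three steps most likely to fail:

Step 7 (ring expansion: reactivity at the hindered C1 and control of C6). The fallback sets out from 9 (with 10 as the alkyne source) and comes back at 14. Ion-pair control is replaced by a covalent, traceless auxiliary. Lithiated 10 is acylated with the appropriate enantiomer of 8-phenylmenthyl chloroformate to give the 8-phenylmenthyl alkynoate F1. The potassium enolate of 9 (KH, 18-crown-6, THF) is ring-expanded with it to the 8-phenylmenthyl ester F2, whose C6 epimers are diastereomers, biased by the auxiliary and separable on silica. HF·pyridine then removes the silyl group, the butenolide closes with loss of 8-phenylmenthol (recovered), and the route continues from 14.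

Step 8 (chemoselective reduction of the C4 ketone beside the C8 ketone). The fallback sets out from 14 and comes back at 16, avoiding the alcohol altogether. The dianion (KN(SiMe3)2, 2.2 equiv, THF, −78 °C; first C1–H, then C5–H) is sulfonylated with PhNTf2 (1.0 equiv) at the more reactive C4 enolate oxygen to give the dienyl triflate F3. Pd(OAc)2/PPh3 with HCO2H and Bu3N in DMF at 60 °C then replaces the triflate by hydrogen to give 16.

Step 11 (catalyst-controlled dynamic kinetic resolution at C1/C8). The fallback sets out from 17 and comes back at 18, using a ring-relay under thermodynamic control. K2CO3 in MeOH at 0 °C removes the acetate, and the hydroxy ketone closes to the five-membered lactol F4. Its C1 equilibrates (cat. DBU) so that the C1–C2 bond is trans to the C9 homoprenyl group on the new ring. NaBH4/CeCl3 in MeOH at −40 °C reduces the open keto form from the face opposite the side chain to the diol F5. Ac2O (1.05 equiv) with 2,4,6-collidine in CH2Cl2 at −20 °C acetylates the primary hydroxyl only and gives 18.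

**Further compounds**
F1 | step 7 | 8-phenylmenthyl 4-[(tert-butyldimethylsilyl)oxy]but-2-ynoate (one enantiomer; the structures of F1 and F2 do not show the hand of the auxiliary) | CC(C)(C)[Si](C)(C)OCC#CC(=O)OC1CC(C)CCC1C(C)(C)c1ccccc1
F2 | step 7 | ring-expanded 8-phenylmenthyl ester (analogue of 13 with the 8-phenylmenthyl ester on C3) | CC(=O)OC[C@@H](CCC=C(C)C)C1/C(CO[Si](C)(C)C(C)(C)C)=C(C(=O)OC2CC(C)CCC2C(C)(C)c2ccccc2)\C(=O)C[C@@H](C)CC1=O
F3 | step 8 | dienyl triflate (14 with C4(OTf)=C5, C8 ketone kept) | CC(=O)OC[C@@H](CCC=C(C)C)C1C2=C(C(=O)OC2)/C(OS(=O)(=O)C(F)(F)F)=C\[C@@H](C)CC1=O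
F4 | step 11 | lactol (hemiketal between the side-chain CH2O and C8 of deacetylated 17) | O1C[C@@H](CCC=C(C)C)[C@@H]2C3=C(C(=O)OC3)[C@@H]3C[C@@H]3[C@@H](C)CC12O
F5 | step 11 | diol (deacetyl target) | OC[C@@H](CCC=C(C)C)[C@@H]1C2=C(C(=O)OC2)[C@@H]2C[C@@H]2[C@@H](C)C[C@@H]1O
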